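**Assumption:** the target SMILES contains no stereocentre (the molecule is achiral), so "single enantiomer" requires no stereocontrol and nothing can be scrambled.

## Retrosynthetic overview

1. The target is ring C (5-methylpyrogallol) carrying the ring D hemimellitate on its middle oxygen and the asterric-acid unit (rings A–B) on one outer oxygen; the last step is hydrogenolysis of four benzyl ethers.
2. The two aryl esters are cut next: the hindered C–D ester is made last, the (A–B)–C ester before it, both through acid chlorides.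
3. The three ring C oxygens are told apart by starting from atranol: one OH is benzylated, the other is acylated by the A–B acid, and the aldehyde becomes the middle OH by Baeyer–Villiger oxidation.
4. The A–B acid comes from an Ullmann diaryl ether coupling of a ring A phenol (Duff, Dakin, benzylation) with a ring B bromoaldehyde (ortho-lithiation/formylation, SNAr with BnOH), then Pinnick oxidation.
5. The ring D acid comes from C–H borylation/oxidation of dimethyl 2-bromoisophthalate, benzylation and Br/Mg exchange–CO2. No ring is constructed: four bought benzene rings are joined in the order A–B, (A–B)–C, C–D.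

## Route

**Step 1**
Reactants: 1 methyl 2-hydroxy-3-methoxybenzoate
Product: 2 methyl 5-formyl-2-hydroxy-3-methoxybenzoate
Conditions: hexamethylenetetramine (2 equiv), TFA, 80 °C; then 2 M HCl (aq), 60 °C
Reagents that add atoms: hexamethylenetetramine C1N2CN3CN1CN(C2)C3; water O
Why: Duff formylation goes para to the phenol because both ortho positions are blocked, and the methyl ester survives TFA.

**Step 2**
Reactants: 2 methyl 5-formyl-2-hydroxy-3-methoxybenzoate
Product: 4 methyl 2,5-dihydroxy-3-methoxybenzoate, via aryl formate 3 (not isolated)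
Conditions: 30% H2O2 (aq), NaOH (aq), THF, 0 °C → rt, N2; then HCl (aq)
Reagents that add atoms: hydrogen peroxide OO
Why: Dakin oxidation of a para-hydroxybenzaldehyde (aryl migration to the formate, then saponification), with the salicylate ester shielded by the adjacent phenoxide.

**Step 3**
Reactants: 4 methyl 2,5-dihydroxy-3-methoxybenzoate
Product: 5 methyl 5-(benzyloxy)-2-hydroxy-3-methoxybenzoate
Conditions: BnBr (1.05 equiv), K2CO3 (1.1 equiv), acetone, reflux
Reagents that add atoms: benzyl bromide BrCc1ccccc1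
Why: Williamson etherification is selective for the 5-OH because the 2-OH is hydrogen-bonded to the ester carbonyl and flanked by OMe.

**Step 4**
Reactants: 6 1-bromo-3-fluoro-5-methylbenzene
Product: 9 2-bromo-6-fluoro-4-methylbenzaldehyde, via aryllithium 7 (not isolated), via lithium hemiaminal alkoxide 8 (not isolated)
Conditions: LDA (1.1 equiv, commercial solution), THF, −78 °C; DMF, −78 → −20 °C; then HCl (aq)
Reagents that add atoms: N,N-dimethylformamide CN(C)C=O
Why: Directed ortho-lithiation removes the most acidic proton between Br and F (−78 °C avoids benzyne formation), and DMF formylates the aryllithium.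

**Step 5**
Reactants: 9 2-bromo-6-fluoro-4-methylbenzaldehyde
Product: 10 2-(benzyloxy)-6-bromo-4-methylbenzaldehyde
Conditions: BnOH (1.1 equiv), K2CO3, DMF, 70 °C
Reagents that add atoms: benzyl alcohol OCc1ccccc1
Why: SNAr displaces the fluoride activated by the ortho aldehyde while the bromide stays for the next step.

**Step 6**
Reactants: 5 methyl 5-(benzyloxy)-2-hydroxy-3-methoxybenzoate; 10 2-(benzyloxy)-6-bromo-4-methylbenzaldehyde
Product: 11 methyl 5-(benzyloxy)-2-[3-(benzyloxy)-2-formyl-5-methylphenoxy]-3-methoxybenzoate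
Conditions: CuI (10 mol%), N,N-dimethylglycine hydrochloride (30 mol%), Cs2CO3 (2 equiv), 1,4-dioxane, 100 °C
Reagents that add atoms: none
Why: Ligand-accelerated Ullmann diaryl ether synthesis, helped by the ortho-formyl group on the bromide, with only one free OH and one halide present.

**Step 7**
Reactants: 11 methyl 5-(benzyloxy)-2-[3-(benzyloxy)-2-formyl-5-methylphenoxy]-3-methoxybenzoate
Product: 12 2-(benzyloxy)-6-[4-(benzyloxy)-2-methoxy-6-(methoxycarbonyl)phenoxy]-4-methylbenzoic acid
Conditions: NaClO2, NaH2PO4, 2-methyl-2-butene, tBuOH/THF/H2O, 0 °C → rt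
Reagents that add atoms: sodium chlorite [Na+].[O-]Cl=O
Why: Pinnick oxidation converts the hindered aldehyde into the acid without touching the methyl ester or benzyl ethers, the alkene trapping HOCl before it chlorinates the electron-rich rings.

**Step 8**
Reactants: 13 dimethyl 2-bromobenzene-1,3-dicarboxylate
Product: 15 dimethyl 2-bromo-5-hydroxybenzene-1,3-dicarboxylate, via pinacol boronate 14 (not isolated)
Conditions: [Ir(OMe)(cod)]2 (1.5 mol%), dtbpy (3 mol%), B2pin2 (0.75 equiv), THF, 80 °C; then KHSO5 (oxone), acetone/H2O, rt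
Reagents that add atoms: potassium peroxymonosulfate [K+].[O-]S(=O)(=O)OO
Why: Sterically controlled Ir-catalysed C–H borylation hits C5, the only C–H without an ortho substituent, and ipso-oxidation of the boronate gives the phenol para to bromine.

**Step 9**
Reactants: 15 dimethyl 2-bromo-5-hydroxybenzene-1,3-dicarboxylate
Product: 16 dimethyl 5-(benzyloxy)-2-bromobenzene-1,3-dicarboxylate
Conditions: BnBr, K2CO3, DMF, rt
Reagents that add atoms: benzyl bromide BrCc1ccccc1
Why: Williamson etherification of the single, acidic phenol.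

**Step 10**
Reactants: 16 dimethyl 5-(benzyloxy)-2-bromobenzene-1,3-dicarboxylate
Product: 18 4-(benzyloxy)-2,6-bis(methoxycarbonyl)benzoic acid, via arylmagnesium chloride 17 (not isolated)
Conditions: iPrMgCl·LiCl (1.1 equiv), THF, −40 °C; CO2 (gas), −40 °C → rt; then 1 M HCl
Reagents that add atoms: carbon dioxide O=C=O
Why: Br/Mg exchange at the bromide flanked by two chelating esters outruns ester addition at −40 °C, and carboxylation gives the central acid already distinguished from the two methyl esters.

**Step 11**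
Reactants: 19 2,6-dihydroxy-4-methylbenzaldehyde (atranol)
Product: 20 2-(benzyloxy)-6-hydroxy-4-methylbenzaldehyde
Conditions: BnBr (1.0 equiv), K2CO3 (1.0 equiv), DMF, rt
Reagents that add atoms: benzyl bromide BrCc1ccccc1
Why: Mono-Williamson etherification of the symmetric diol stops after one alkylation because the remaining OH is locked in a strong hydrogen bond to the aldehyde.

**Step 12**
Reactants: 12 2-(benzyloxy)-6-[4-(benzyloxy)-2-methoxy-6-(methoxycarbonyl)phenoxy]-4-methylbenzoic acid; 20 2-(benzyloxy)-6-hydroxy-4-methylbenzaldehyde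
Product: 22 3-(benzyloxy)-2-formyl-5-methylphenyl 2-(benzyloxy)-6-[4-(benzyloxy)-2-methoxy-6-(methoxycarbonyl)phenoxy]-4-methylbenzoate, via acid chloride 21 (not isolated)
Conditions: (COCl)2, DMF (cat.), CH2Cl2, 0 °C → rt, evaporate; then 20, Et3N, DMAP (cat.), CH2Cl2, 0 °C → rt
Reagents that add atoms: none
Why: DMAP-catalysed esterification through the acid chloride acylates the only free OH, and ring A has no free position ortho to the ether oxygen, so xanthone formation is impossible.

**Step 13**
Reactants: 22 3-(benzyloxy)-2-formyl-5-methylphenyl 2-(benzyloxy)-6-[4-(benzyloxy)-2-methoxy-6-(methoxycarbonyl)phenoxy]-4-methylbenzoate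
Product: 24 3-(benzyloxy)-2-hydroxy-5-methylphenyl 2-(benzyloxy)-6-[4-(benzyloxy)-2-methoxy-6-(methoxycarbonyl)phenoxy]-4-methylbenzoate, via aryl formate 23 (not isolated)
Conditions: mCPBA (2 equiv), CH2Cl2, 0 °C → rt; then HCl (cat.), MeOH, rt
Reagents that add atoms: 3-chloroperoxybenzoic acid OOC(=O)c1cccc(Cl)c1
Why: Baeyer–Villiger oxidation (aryl migration favoured by the ortho benzyloxy and para methyl groups) turns the aldehyde into the middle oxygen of ring C, and acid-catalysed methanolysis frees it without cleaving or migrating the hindered neighbouring ester.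

**Step 14**
Reactants: 18 4-(benzyloxy)-2,6-bis(methoxycarbonyl)benzoic acid; 24 3-(benzyloxy)-2-hydroxy-5-methylphenyl 2-(benzyloxy)-6-[4-(benzyloxy)-2-methoxy-6-(methoxycarbonyl)phenoxy]-4-methylbenzoate
Product: 26 tetra-O-benzyl derivative of the target (benzyl ethers on the ring A 5-OH, ring B 6-OH, ring C outer OH and ring D 4-OH), via acid chloride 25 (not isolated)
Conditions: (COCl)2, DMF (cat.), CH2Cl2, 0 °C → rt, evaporate; then 24, Et3N, DMAP (1 equiv), CH2Cl2, rt → 40 °C
Reagents that add atoms: none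
Why: Esterification through the acylpyridinium of the acid chloride acylates the one remaining OH, and the 2,6-disubstituted benzoate already on ring C is too hindered to migrate under the amine base.

**Step 15**
Reactants: 26 tetra-O-benzyl derivative of the target
Product: 27 target
Conditions: H2 (1 atm), 10% Pd/C, EtOAc/THF, rt
Reagents that add atoms: none
Why: Neutral hydrogenolysis removes all four benzyl ethers and leaves the aryl esters, methyl esters and diaryl ether intact, with no base present to move an acyl group onto the freed ring C phenol.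

## Compound list

1 | methyl 2-hydroxy-3-methoxybenzoate | COC(=O)c1cccc(OC)c1O | starting material
2 | methyl 5-formyl-2-hydroxy-3-methoxybenzoate | COC(=O)c1cc(C=O)cc(OC)c1O | intermediate
3 | methyl 5-(formyloxy)-2-hydroxy-3-methoxybenzoate | COC(=O)c1cc(OC=O)cc(OC)c1O | intermediate (not isolated)
4 | methyl 2,5-dihydroxy-3-methoxybenzoate | COC(=O)c1cc(O)cc(OC)c1O | intermediate
5 | methyl 5-(benzyloxy)-2-hydroxy-3-methoxybenzoate | COC(=O)c1cc(OCc2ccccc2)cc(OC)c1O | intermediate
6 | 1-bromo-3-fluoro-5-methylbenzene | Cc1cc(F)cc(Br)c1 | starting material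
7 | (2-bromo-6-fluoro-4-methylphenyl)lithium | [Li]c1c(F)cc(C)cc1Br | intermediate (not isolated)
8 | lithium (2-bromo-6-fluoro-4-methylphenyl)(dimethylamino)methanolate (racemic, transient) | [Li+].[O-]C(N(C)C)c1c(F)cc(C)cc1Br | intermediate (not isolated)
9 | 2-bromo-6-fluoro-4-methylbenzaldehyde | Cc1cc(F)c(C=O)c(Br)c1 | intermediate
10 | 2-(benzyloxy)-6-bromo-4-methylbenzaldehyde | Cc1cc(Br)c(C=O)c(OCc2ccccc2)c1 | intermediate
11 | methyl 5-(benzyloxy)-2-[3-(benzyloxy)-2-formyl-5-methylphenoxy]-3-methoxybenzoate | COC(=O)c1cc(OCc2ccccc2)cc(OC)c1Oc1cc(C)cc(OCc2ccccc2)c1C=O | intermediate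
12 | 2-(benzyloxy)-6-[4-(benzyloxy)-2-methoxy-6-(methoxycarbonyl)phenoxy]-4-methylbenzoic acid (di-O-benzyl asterric acid) | COC(=O)c1cc(OCc2ccccc2)cc(OC)c1Oc1cc(C)cc(OCc2ccccc2)c1C(=O)O | intermediate
13 | dimethyl 2-bromobenzene-1,3-dicarboxylate | COC(=O)c1cccc(C(=O)OC)c1Br | starting material
14 | dimethyl 2-bromo-5-(4,4,5,5-tetramethyl-1,3,2-dioxaborolan-2-yl)benzene-1,3-dicarboxylate | COC(=O)c1cc(B2OC(C)(C)C(C)(C)O2)cc(C(=O)OC)c1Br | intermediate (not isolated)
15 | dimethyl 2-bromo-5-hydroxybenzene-1,3-dicarboxylate | COC(=O)c1cc(O)cc(C(=O)OC)c1Br | intermediate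
16 | dimethyl 5-(benzyloxy)-2-bromobenzene-1,3-dicarboxylate | COC(=O)c1cc(OCc2ccccc2)cc(C(=O)OC)c1Br | intermediate
17 | [4-(benzyloxy)-2,6-bis(methoxycarbonyl)phenyl]magnesium chloride | COC(=O)c1cc(OCc2ccccc2)cc(C(=O)OC)c1[Mg]Cl | intermediate (not isolated)
18 | 4-(benzyloxy)-2,6-bis(methoxycarbonyl)benzoic acid | COC(=O)c1cc(OCc2ccccc2)cc(C(=O)OC)c1C(=O)O | intermediate
19 | 2,6-dihydroxy-4-methylbenzaldehyde (atranol) | Cc1cc(O)c(C=O)c(O)c1 | starting material
20 | 2-(benzyloxy)-6-hydroxy-4-methylbenzaldehyde | Cc1cc(O)c(C=O)c(OCc2ccccc2)c1 | intermediate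
21 | 2-(benzyloxy)-6-[4-(benzyloxy)-2-methoxy-6-(methoxycarbonyl)phenoxy]-4-methylbenzoyl chloride | COC(=O)c1cc(OCc2ccccc2)cc(OC)c1Oc1cc(C)cc(OCc2ccccc2)c1C(=O)Cl | intermediate (not isolated)
22 | 3-(benzyloxy)-2-formyl-5-methylphenyl 2-(benzyloxy)-6-[4-(benzyloxy)-2-methoxy-6-(methoxycarbonyl)phenoxy]-4-methylbenzoate | COC(=O)c1cc(OCc2ccccc2)cc(OC)c1Oc1cc(C)cc(OCc2ccccc2)c1C(=O)Oc1cc(C)cc(OCc2ccccc2)c1C=O | intermediate
23 | 3-(benzyloxy)-2-(formyloxy)-5-methylphenyl 2-(benzyloxy)-6-[4-(benzyloxy)-2-methoxy-6-(methoxycarbonyl)phenoxy]-4-methylbenzoate | COC(=O)c1cc(OCc2ccccc2)cc(OC)c1Oc1cc(C)cc(OCc2ccccc2)c1C(=O)Oc1cc(C)cc(OCc2ccccc2)c1OC=O | intermediate (not isolated)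
24 | 3-(benzyloxy)-2-hydroxy-5-methylphenyl 2-(benzyloxy)-6-[4-(benzyloxy)-2-methoxy-6-(methoxycarbonyl)phenoxy]-4-methylbenzoate | COC(=O)c1cc(OCc2ccccc2)cc(OC)c1Oc1cc(C)cc(OCc2ccccc2)c1C(=O)Oc1cc(C)cc(OCc2ccccc2)c1O | intermediate
25 | 4-(benzyloxy)-2,6-bis(methoxycarbonyl)benzoyl chloride | COC(=O)c1cc(OCc2ccccc2)cc(C(=O)OC)c1C(=O)Cl | intermediate (not isolated)
26 | 1,3-dimethyl 2-[2-(benzyloxy)-6-({2-(benzyloxy)-6-[4-(benzyloxy)-2-methoxy-6-(methoxycarbonyl)phenoxy]-4-methylbenzoyl}oxy)-4-methylphenyl] 5-(benzyloxy)benzene-1,2,3-tricarboxylate | COC(=O)c1cc(OCc2ccccc2)cc(OC)c1Oc1cc(C)cc(OCc2ccccc2)c1C(=O)Oc1cc(C)cc(OCc2ccccc2)c1OC(=O)c1c(C(=O)OC)cc(OCc2ccccc2)cc1C(=O)OC | intermediate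
27 | target (achiral) | COC(=O)c1cc(O)cc(OC)c1Oc1cc(C)cc(O)c1C(=O)Oc1cc(C)cc(O)c1OC(=O)c1c(C(=O)OC)cc(O)cc1C(=O)OC | target

## Totals

Total step count: 15.
Longest linear sequence: 9 steps (steps 1, 2, 3, 6, 7, 12, 13, 14, 15).

## The three steps most likely to fail

**Step 14 (ester between the ring D acid and the middle OH of ring C).** Both partners are 2,6-disubstituted, and the phenol in 24 sits between a benzyloxy group and the bulky A–B ester. If the coupling stalls, or forcing conditions let the A–B acyl group move, the order of the two acylations is reversed so that the ring D acid meets a phenol flanked only by small ethers. This fallback sets out from 20 and comes back at 26. 20 is protected (MOMCl, iPr2NEt, CH2Cl2) as 2-(benzyloxy)-6-(methoxymethoxy)-4-methylbenzaldehyde F4. Baeyer–Villiger oxidation (mCPBA, CH2Cl2) gives 2-(benzyloxy)-6-(methoxymethoxy)-4-methylphenyl formate F5, which K2CO3 (cat.) in MeOH converts into 2-(benzyloxy)-6-(methoxymethoxy)-4-methylphenol F6. F6 is acylated with acid chloride 25 (Et3N, DMAP) to give 2-[2-(benzyloxy)-6-(methoxymethoxy)-4-methylphenyl] 1,3-dimethyl 5-(benzyloxy)benzene-1,2,3-tricarboxylate F7. Acidic methanolysis of the acetal (HCl, MeOH, 0 °C) gives 2-[2-(benzyloxy)-6-hydroxy-4-methylphenyl] 1,3-dimethyl 5-(benzyloxy)benzene-1,2,3-tricarboxylate F8. Its unhindered outer OH is then acylated with acid chloride 21 (from 12) to give 26. This costs two extra steps and bypasses 22 and 24.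

**Step 6 (Ullmann coupling of a chelated, doubly ortho-substituted phenol with an ortho-formyl aryl bromide).** The phenoxide of 5 is a poor nucleophile and the aldehyde may not tolerate hot carbonate. The fallback moves the coupling to the carboxylic acid oxidation level, where the ortho carboxylate binds copper and drives the classical Ullmann–Goldberg condensation. It sets out from 10 (with 5) and comes back at 12. Pinnick oxidation of 10 gives 2-(benzyloxy)-6-bromo-4-methylbenzoic acid F1. F1 is condensed with 5 (Cu powder, CuI (cat.), K2CO3, pyridine/DMF, 120 °C) to give 12 directly, so 11 is bypassed and the step count is unchanged.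

**Step 13 (Baeyer–Villiger oxidation on the advanced aldehyde 22).** One ortho oxygen is acylated and therefore a weaker donor, so hydride migration to the carboxylic acid may compete, and unmasking a phenol next to an aryl ester carries an acyl-migration risk. The fallback oxidises before acylating and then relies on steric discrimination of a catechol. It sets out from 20 and comes back at 24. Dakin oxidation of 20 (H2O2, NaOH, THF/H2O) proceeds through 2-(benzyloxy)-6-hydroxy-4-methylphenyl formate F2 to 3-(benzyloxy)-5-methylbenzene-1,2-diol F3. F3 is acylated with acid chloride 21 (from 12; pyridine, CH2Cl2, −20 °C) at the outer OH, which has only one ortho neighbour and is the hydrogen-bond donor of the pair, to give 24. Here 22 is bypassed and the step count is unchanged.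

## Further compounds

F1 | step 6 | 2-(benzyloxy)-6-bromo-4-methylbenzoic acid | Cc1cc(Br)c(C(=O)O)c(OCc2ccccc2)c1
F2 | step 13 | 2-(benzyloxy)-6-hydroxy-4-methylphenyl formate | Cc1cc(O)c(OC=O)c(OCc2ccccc2)c1
F3 | step 13 | 3-(benzyloxy)-5-methylbenzene-1,2-diol | Cc1cc(O)c(O)c(OCc2ccccc2)c1
F4 | step 14 | 2-(benzyloxy)-6-(methoxymethoxy)-4-methylbenzaldehyde | Cc1cc(OCOC)c(C=O)c(OCc2ccccc2)c1
F5 | step 14 | 2-(benzyloxy)-6-(methoxymethoxy)-4-methylphenyl formate | Cc1cc(OCOC)c(OC=O)c(OCc2ccccc2)c1
F6 | step 14 | 2-(benzyloxy)-6-(methoxymethoxy)-4-methylphenol | Cc1cc(OCOC)c(O)c(OCc2ccccc2)c1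
F7 | step 14 | 2-[2-(benzyloxy)-6-(methoxymethoxy)-4-methylphenyl] 1,3-dimethyl 5-(benzyloxy)benzene-1,2,3-tricarboxylate | COC(=O)c1cc(OCc2ccccc2)cc(C(=O)OC)c1C(=O)Oc1c(OCOC)cc(C)cc1OCc1ccccc1
F8 | step 14 | 2-[2-(benzyloxy)-6-hydroxy-4-methylphenyl] 1,3-dimethyl 5-(benzyloxy)benzene-1,2,3-tricarboxylate | COC(=O)c1cc(OCc2ccccc2)cc(C(=O)OC)c1C(=O)Oc1c(O)cc(C)cc1OCc1ccccc1
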